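E takes Q for good, and what X in this flask can hold at the end is a leftover of Q.

X 1.0 mM; Q 1.30 mM; E 0.500 mM; time 10 min

    X + Q ⇌ X.Q (K1 = 746 M⁻¹, k1 = 75.7 M⁻¹ s⁻¹)
    Q + E → Q.E (k2 = 40.1 M⁻¹ s⁻¹)
    X.Q ⇌ L (K3 = 0.555, k3 = 0.0231 s⁻¹)

1. part of the X gone at 10 min
2. the L standing at 10 min, as a percentage of the X charged

This reckoning carries 0.800 mM, the spare Q: the Q charged minus the E charged. Free Q plus X.Q plus L minus remaining E holds that value through the run, since each step trades these one for one.

X and Q start at a forward rate of 0.0984 mM s⁻¹, and E's draw on Q is 0.26 of that. With X.Q and L in their equilibrium ratio, the combined binding constant is 1160 M⁻¹. Balancing forward against back gives a quadratic for the amount held, b: b equals that constant times (X charged minus b) times (spare Q minus b). Its smaller root is 0.345 mM.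

The forward rate therefore shrinks by three factors: 0.615 for E's removal of Q, 0.569 for Q bound, and 0.655 for X bound. It ends at 0.0225 mM s⁻¹, which equals the back rate.

With free Q at that end value, E's half-life is 0.634 min, far shorter than the time, and the relaxation half-life of X.Q and L, 0.178 min, is also short. So the reckoning commits to 34.5% of X gone and 12.3% as L.

The forecast gives 34.5% and 12.3%, reading the end state as “their equilibrium on that remaining Q”, the same route as this reckoning.

The simulation gives 34.5% and 12.3%, with E at 0% after 10.0 min. After 1.00 min in this flask, free Q plus X.Q plus L minus E reads 0.800 mM, the spare Q. The neighbouring flask charges 5.2 mM of Q, so its spare Q is 4.70 mM. The same quadratic holds 0.818 mM, which is 81.8% of X gone and 29.2% as L. That neighbouring flask, simulated, gives 81.8% gone and 29.2% as L.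

The constants used here are made up; what happens was integrated by code.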